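1. In a one-step world with dissolved gas as a steady partner, substrate falls by a fixed fraction per hour, whatever the charge (the pseudo-first-order case). Here are the flasks, the readings and the questions.

| flask | substrate | gas phase | remark | time |
|---|---|---|---|---|
| Thursday's | 0.70 M | 19 mM (held) | run made earlier |  |
| Friday's | 1.1 M | 19 mM (held) | run made earlier |  |
| flask | 0.50 M | 19 mM (held) |  | 25 h |

| run | time / h | target / % | substrate / % |
|---|---|---|---|
| Thursday's | 4.00 | 5.1 | 93.8 |
| Thursday's | 10.0 | 12.4 | 85.8 |
| Thursday's | 20.0 | 22.0 | 73.9 |
| Thursday's | 30.0 | 29.8 | 62.7 |
| Friday's | 2.50 | 2.8 | 96.4 |
| Friday's | 6.00 | 7.0 | 92.0 |
| Friday's | 12.0 | 14.0 | 84.1 |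
| Friday's | 30.0 | 29.5 | 64.6 |

(scatter of a reading: 0.3 percentage points)

- what was read earlier has a scatter of 0.3 percentage points, one standard deviation
- at the start none of the gas phase is in solution

- north-west: doubling the transfer coefficient of the gas phase, all else as stated
- south: doubling the saturation concentration of gas phase, all else as stated

* the target standing at 25 h, as a percentage of the substrate charged
* the change that raises the amount of target at 25 h, in percent of the substrate charged most ("none" if none brings more than 2 percentage points) (north-west / south / none)
* amount of target at 25 h, in percent of the substrate charged, after north-west

2. I turned the question round. If gas transfer set the rate, gas would enter at a fixed molar rate, and the percentage lost would shrink in proportion to the charge. From Thursday's 37.3% at 30.0 h, Friday's run should then have lost 23.7%. It lost 35.4%, more than that, so I took dissolved gas near saturation as the concentration setting the order.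

3. Thursday's last reading gave 0.0156 /h. This is the loss constant: the logarithm of charged over remaining substrate, divided by the time. Friday's gave 0.0146 /h, and I read that small gap as the cost of transfer.

4. For the new flask, I reckoned from the constant that 67.8% of the substrate charged would remain. Thursday's target per substrate lost averaged 0.821 in the readings at 20.0 h and 30.0 h, so I reckoned 26.5% target. Doubling the transfer coefficient could recover part of that gap, and I put the gain in target below 2 percentage points. Doubling saturation should double the constant if the gas enters at first order, so I chose south.

5. The forecast gave 26.4% (25.5% to 27.4%), south, and 27% (26% to 28.3%) after north-west. Its ground for south was this: “Doubling saturation should nearly double the rate if the reaction is first order in dissolved gas”.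

6. The new flask gave 26.8% target. The best change was south, which brought 15 points, more than the 0.55 points that north-west brought, and north-west reached 27.4%.

    substrate + dissolved gas → target (k = 0.780 /M/h)
    dissolved gas + target → over-reaction product (k = 0.340 /M/h)
    substrate → side product (k = 0.00140 /h)
    gas phase ⇌ dissolved gas, rate k4*(csat - [dissolved gas]) (kL = 6.90 /h)

The loss constant gave 67.8% substrate for the new flask, which held 68.0%, and 39.2% for the same charge read at 2.5 d, which held 39.3%. At 25.0 h the new flask held dissolved gas at 0.0182 M against a saturation of 19 mM. At that time in the new flask, target was made 5.82 times faster than it was used up, each step taken net.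

The readings were generated by integration with made-up constants.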